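**Retrosynthetic overview**
- Target 19 ⇐ Δ4 alkene 18 by a singlet-oxygen ene reaction, which installs the 5α-OOH and the C4=C15 methylene in the last step.
- 18 ⇐ bicyclic enone 16 (Luche reduction, isobutyrylation) ⇐ silyl enol ether 15 (Saegusa oxidation).
- Rings A and B are formed together, in one intramolecular Diels–Alder reaction of the acyclic triene 14 (bonds C1–C2 and C5–C10); this step also creates the quaternary C10.
- 14 ⇐ aldehyde 11 (Wittig, silylation) ⇐ syn acetate 10, from zinc-mediated coupling of allyl bromide 7 with 3-methylbut-3-enal 2 (sets C7, C8 and the acrylate) and lipase resolution.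
- 7 ⇐ Morita–Baylis–Hillman adduct of 3,3-dimethoxypropanal and methyl acrylate.

Assumption: the SMILES is read as the (3S,5S,7R,8R,10R) enantiomer (normal eudesmane series, 10β-methyl); eudesmane numbering C1–C15 is used for all ring positions.

**Route**

Step 1
Reactants: 1 3-methylbut-3-en-1-ol
Product: 2 3-methylbut-3-enal
Conditions: PhI(OAc)2 (1.1 equiv), TEMPO (10 mol %), CH2Cl2, 0 °C to rt; dried solution used at once
Reagents that add atoms: none
Why: TEMPO-catalysed alcohol oxidation stops at the aldehyde under near-neutral conditions, so the β,γ-double bond does not move into conjugation; no stereocentre is formed.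

Step 2
Reactants: 3 methyl 3,3-dimethoxypropanoate
Product: 4 3,3-dimethoxypropanal
Conditions: i-Bu2AlH (1.05 equiv), CH2Cl2, −78 °C; aqueous Rochelle salt work-up
Reagents that add atoms: none
Why: Partial ester reduction, in which the aluminium hemiacetal is stable at −78 °C and releases the aldehyde only on work-up; no stereocentre is formed.

Step 3
Reactants: 4 3,3-dimethoxypropanal; 5 methyl acrylate
Product: 6 methyl 3-hydroxy-5,5-dimethoxy-2-methylidenepentanoate (racemic)
Conditions: DABCO (0.5 equiv), methyl acrylate (3 equiv), neat, rt, 5 d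
Reagents that add atoms: none
Why: Morita–Baylis–Hillman reaction of an unhindered aliphatic aldehyde; the carbinol centre is racemic and is removed in step 4.

Step 4
Reactants: 6 methyl 3-hydroxy-5,5-dimethoxy-2-methylidenepentanoate
Product: 7 methyl (2Z)-2-(bromomethyl)-5,5-dimethoxypent-2-enoate
Conditions: N-bromosuccinimide, Me2S, CH2Cl2, 0 °C to rt
Reagents that add atoms: N-bromosuccinimide (O=C1CCC(=O)N1Br)
Why: Corey–Kim-type activation of the allylic alcohol as an alkoxysulfonium ion followed by SN2′ attack of bromide gives the rearranged primary allyl bromide with the thermodynamically preferred geometry (CH2Br cis to the chain, ester trans).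

Step 5
Reactants: 2 3-methylbut-3-enal; 7 methyl (2Z)-2-(bromomethyl)-5,5-dimethoxypent-2-enoate
Product: 9 methyl (3RS,4RS)-3-(2,2-dimethoxyethyl)-4-hydroxy-6-methyl-2-methylidenehept-6-enoate, via allylzinc bromide 8 (not isolated)
Conditions: Zn dust, THF/saturated aqueous NH4Cl (1:1), 0 °C to rt; 2 in excess
Reagents that add atoms: none
Why: Barbier-type allylation in which the γ-carbon of the allylzinc attacks the aldehyde through a chair Zimmerman–Traxler transition state; the crotyl-type geometry (chain cis to CH2Zn) gives the syn adduct, so C7 and C8 are set relative to each other (racemic) and the α-methylene ester is formed in the same step.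

Step 6
Reactants: 9 methyl (3RS,4RS)-3-(2,2-dimethoxyethyl)-4-hydroxy-6-methyl-2-methylidenehept-6-enoate
Product: 10 methyl (3R,4R)-4-acetoxy-3-(2,2-dimethoxyethyl)-6-methyl-2-methylidenehept-6-enoate
Conditions: Amano lipase PS (Burkholderia cepacia), vinyl acetate (3 equiv), MTBE, 30 °C, stopped near 50 % conversion
Reagents that add atoms: vinyl acetate (C=COC(C)=O)
Why: Lipase-catalysed kinetic resolution by transesterification, in which the Kazlauskas rule predicts faster acylation of the (4R)-carbinol (branched C3 side large, methallyl side medium); this gives the (3R,4R)-acetate, which is already the 8-acetoxy group of the target, and leaves the (3S,4S)-alcohol behind.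

Step 7
Reactants: 10 methyl (3R,4R)-4-acetoxy-3-(2,2-dimethoxyethyl)-6-methyl-2-methylidenehept-6-enoate
Product: 11 methyl (3R,4R)-4-acetoxy-6-methyl-2-methylidene-3-(2-oxoethyl)hept-6-enoate
Conditions: Amberlyst-15, acetone/H2O (20:1), rt
Reagents that add atoms: water (O)
Why: Acid-catalysed acetal hydrolysis; with the carbinol acetylated no lactone can form, and the stereocentres are not α to the new aldehyde.

Step 8
Reactants: 11 methyl (3R,4R)-4-acetoxy-6-methyl-2-methylidene-3-(2-oxoethyl)hept-6-enoate; 12 3-(triphenyl-λ5-phosphanylidene)butan-2-one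
Product: 13 methyl (3R,4R)-4-acetoxy-6-methyl-2-methylidene-3-[(2E)-3-methyl-4-oxopent-2-en-1-yl]hept-6-enoate
Conditions: toluene, 90 °C
Reagents that add atoms: none
Why: Wittig olefination with a stabilised ylide gives the (E)-trisubstituted enone (C4=C5 with the C15 methyl) without touching the acetate or the acrylate.

Step 9
Reactants: 13 methyl (3R,4R)-4-acetoxy-6-methyl-2-methylidene-3-[(2E)-3-methyl-4-oxopent-2-en-1-yl]hept-6-enoate
Product: 14 methyl (3R,4R)-4-acetoxy-3-[(2E)-4-[(tert-butyldimethylsilyl)oxy]-3-methylpenta-2,4-dien-1-yl]-6-methyl-2-methylidenehept-6-enoate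
Conditions: TBSOTf (1.3 equiv), Et3N (2 equiv), CH2Cl2, −78 to 0 °C
Reagents that add atoms: tert-butyldimethylsilyl trifluoromethanesulfonate (CC(C)(C)[Si](C)(C)OS(=O)(=O)C(F)(F)F)
Why: Soft enolisation and O-silylation at the methyl group of the methyl ketone gives the cross-conjugated 2-silyloxy diene with the E geometry of C4=C5 retained.

Step 10
Reactants: 14 methyl (3R,4R)-4-acetoxy-3-[(2E)-4-[(tert-butyldimethylsilyl)oxy]-3-methylpenta-2,4-dien-1-yl]-6-methyl-2-methylidenehept-6-enoate
Product: 15 methyl 8β-acetoxy-3-[(tert-butyldimethylsilyl)oxy]-5αH-eudesma-3,11(13)-dien-12-oate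
Conditions: toluene (0.005 M), BHT, 190 °C, sealed tube, 36 h
Reagents that add atoms: none
Why: Type 1 intramolecular Diels–Alder reaction in which the four-atom tether that becomes ring B brings the 2-silyloxy diene and the 1,1-disubstituted alkene together, so the C1–C2 and C5–C10 bonds, and with them rings A and B, form in one step; the exo-tether chair-like transition state with the large C7 substituent equatorial (the 4-methyl group of the diene disfavours the endo-tether mode, and the still trigonal C10 tolerates the pseudo-axial 8-acetoxy group) places the new C10 methyl cis to the C7 side chain and the C8 acetate and H5 trans to it, and any C5 epimer converges in step 11.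

Step 11
Reactants: 15 methyl 8β-acetoxy-3-[(tert-butyldimethylsilyl)oxy]-5αH-eudesma-3,11(13)-dien-12-oate
Product: 16 methyl 8β-acetoxy-3-oxoeudesma-4,11(13)-dien-12-oate
Conditions: Pd(OAc)2 (1.1 equiv), MeCN, 40 °C
Reagents that add atoms: none
Why: Saegusa–Ito oxidation, in which the regiodefined silyl enol ether from the cycloaddition gives a palladium enolate at C4 and β-hydride elimination towards C5 gives the tetrasubstituted enone; C5 is no longer a stereocentre.

Step 12
Reactants: 16 methyl 8β-acetoxy-3-oxoeudesma-4,11(13)-dien-12-oate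
Product: 17 methyl 8β-acetoxy-3β-hydroxyeudesma-4,11(13)-dien-12-oate
Conditions: NaBH4, CeCl3·7H2O, MeOH, −78 °C
Reagents that add atoms: none
Why: Luche reduction gives clean 1,2-reduction of the enone, with hydride delivered from the α face anti to the axial C10 methyl, so the 3β (pseudo-equatorial) alcohol is formed while the acrylate and the acetate are untouched at −78 °C.

Step 13
Reactants: 17 methyl 8β-acetoxy-3β-hydroxyeudesma-4,11(13)-dien-12-oate
Product: 18 methyl 8β-acetoxy-3β-(2-methylpropanoyloxy)eudesma-4,11(13)-dien-12-oate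
Conditions: isobutyric anhydride (1.5 equiv), Et3N, DMAP (10 mol %), CH2Cl2, 0 °C to rt
Reagents that add atoms: isobutyric anhydride (CC(C)C(=O)OC(=O)C(C)C)
Why: DMAP-catalysed acylation of the unhindered allylic alcohol with retention at C3.

Step 14
Reactants: 18 methyl 8β-acetoxy-3β-(2-methylpropanoyloxy)eudesma-4,11(13)-dien-12-oate
Product: 19 methyl 8β-acetoxy-5α-hydroperoxy-3β-(2-methylpropanoyloxy)eudesma-4(15),11(13)-dien-12-oate
Conditions: O2, tetraphenylporphyrin (1 mol %), CH2Cl2, white LED, −20 °C
Reagents that add atoms: oxygen (O=O)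
Why: Schenck ene reaction of singlet oxygen with the tetrasubstituted Δ4 alkene, in which oxygen bonds to C5 from the α face (anti to the axial C10 methyl and the 3β ester) and takes a hydrogen from the C15 methyl group (methyl hydrogens are abstracted in preference to ring CH2 hydrogens, and H3 geminal to the acyloxy group is not abstracted); this moves the double bond to C4=C15 and sets the 5α-hydroperoxide, while the electron-poor acrylate does not react.

**Compound list**

1 | 3-methylbut-3-en-1-ol | C=C(C)CCO | starting material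
2 | 3-methylbut-3-enal | C=C(C)CC=O | intermediate
3 | methyl 3,3-dimethoxypropanoate | COC(=O)CC(OC)OC | starting material
4 | 3,3-dimethoxypropanal | O=CCC(OC)OC | intermediate
5 | methyl acrylate | C=CC(=O)OC | starting material
6 | methyl 3-hydroxy-5,5-dimethoxy-2-methylidenepentanoate (racemic) | C=C(C(=O)OC)C(O)CC(OC)OC | intermediate
7 | methyl (2Z)-2-(bromomethyl)-5,5-dimethoxypent-2-enoate | BrC/C(C(=O)OC)=C\CC(OC)OC | intermediate
8 | allylzinc bromide formed from 7 (not isolated) | Br[Zn]C/C(C(=O)OC)=C\CC(OC)OC | intermediate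
9 | methyl (3RS,4RS)-3-(2,2-dimethoxyethyl)-4-hydroxy-6-methyl-2-methylidenehept-6-enoate (syn racemate, drawn as 3R,4R) | C=C(C(=O)OC)[C@@H](CC(OC)OC)[C@H](O)CC(C)=C | intermediate
10 | methyl (3R,4R)-4-acetoxy-3-(2,2-dimethoxyethyl)-6-methyl-2-methylidenehept-6-enoate | C=C(C(=O)OC)[C@@H](CC(OC)OC)[C@H](OC(C)=O)CC(C)=C | intermediate
11 | methyl (3R,4R)-4-acetoxy-6-methyl-2-methylidene-3-(2-oxoethyl)hept-6-enoate | C=C(C(=O)OC)[C@@H](CC=O)[C@H](OC(C)=O)CC(C)=C | intermediate
12 | 3-(triphenyl-λ5-phosphanylidene)butan-2-one | CC(=O)C(C)=P(c1ccccc1)(c1ccccc1)c1ccccc1 | starting material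
13 | methyl (3R,4R)-4-acetoxy-6-methyl-2-methylidene-3-[(2E)-3-methyl-4-oxopent-2-en-1-yl]hept-6-enoate | C=C(C(=O)OC)[C@@H](C/C=C(C)/C(C)=O)[C@H](OC(C)=O)CC(C)=C | intermediate
14 | methyl (3R,4R)-4-acetoxy-3-[(2E)-4-[(tert-butyldimethylsilyl)oxy]-3-methylpenta-2,4-dien-1-yl]-6-methyl-2-methylidenehept-6-enoate | C=C(C(=O)OC)[C@@H](C/C=C(C)/C(=C)O[Si](C)(C)C(C)(C)C)[C@H](OC(C)=O)CC(C)=C | intermediate
15 | methyl 8β-acetoxy-3-[(tert-butyldimethylsilyl)oxy]-5αH-eudesma-3,11(13)-dien-12-oate (trans-fused) | C=C(C(=O)OC)[C@H]1C[C@H]2C(C)=C(O[Si](C)(C)C(C)(C)C)CC[C@]2(C)C[C@H]1OC(C)=O | intermediate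
16 | methyl 8β-acetoxy-3-oxoeudesma-4,11(13)-dien-12-oate (7R,8R,10R) | C=C(C(=O)OC)[C@H]1CC2=C(C)C(=O)CC[C@]2(C)C[C@H]1OC(C)=O | intermediate
17 | methyl 8β-acetoxy-3β-hydroxyeudesma-4,11(13)-dien-12-oate | C=C(C(=O)OC)[C@H]1CC2=C(C)[C@@H](O)CC[C@]2(C)C[C@H]1OC(C)=O | intermediate
18 | methyl 8β-acetoxy-3β-(2-methylpropanoyloxy)eudesma-4,11(13)-dien-12-oate | C=C(C(=O)OC)[C@H]1CC2=C(C)[C@@H](OC(=O)C(C)C)CC[C@]2(C)C[C@H]1OC(C)=O | intermediate
19 | methyl 8β-acetoxy-5α-hydroperoxy-3β-(2-methylpropanoyloxy)eudesma-4(15),11(13)-dien-12-oate (3S,5S,7R,8R,10R) | C=C(C(=O)OC)[C@H]1C[C@@]2(OO)C(=C)[C@@H](OC(=O)C(C)C)CC[C@]2(C)C[C@H]1OC(C)=O | target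

**Step count**
Total: 14 steps. Longest linear sequence: 13 steps (3 to 19, steps 2–14); step 1 supplies aldehyde 2 in one step.

**Steps most likely to fail, each with a fallback**

Step 10. The unactivated 1,1-disubstituted dienophile needs about 190 °C, where the acrylate can polymerise, and the ring B substituents control C10 only moderately (a ratio of about 3:1 is expected, with the minor isomer removed after step 11). The fallback sets out from 14 and comes back at 15. The two bonds are made by a metal-mediated stepwise annulation instead of a concerted pericyclic reaction: a cationic complex of monovalent rhodium, generated from [Rh(cod)Cl]2 and AgSbF6 (5 mol %, CH2Cl2 or CF3CH2OH, 25–50 °C), binds the diene and the alkene, closes a rhodacycle by oxidative cyclometallation and releases 15 by reductive elimination. The low temperature protects the acrylate and the metallacycle follows its own stereochemical course at C10. No further compound arises (F0).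

Step 6. The lipase may acylate the hindered carbinol slowly or with low selectivity, and half of the material is lost in any case. The fallback sets out from 7 (with 2) and comes back at 10. Bromide 7 is borylated (B2pin2, Pd2(dba)3 cat., toluene, 50 °C) to methyl (2E)-5,5-dimethoxy-2-[(4,4,5,5-tetramethyl-1,3,2-dioxaborolan-2-yl)methyl]pent-2-enoate F1. Allylboration of 2 with F1 under chiral phosphoric acid catalysis (TRIP, 5 mol %, toluene, −30 °C; the enantiomer of the acid that gives the (3R,4R)-adduct is chosen by trial) goes through a closed chair transition state: the crotyl-type geometry gives the syn adduct and the catalyst sets the absolute configuration. It yields the borate ester methyl (3R,4R)-3-(2,2-dimethoxyethyl)-6-methyl-2-methylidene-4-[(4,4,5,5-tetramethyl-1,3,2-dioxaborolan-2-yl)oxy]hept-6-enoate F2, which is hydrolysed on work-up to the enantioenriched alcohol methyl (3R,4R)-3-(2,2-dimethoxyethyl)-4-hydroxy-6-methyl-2-methylidenehept-6-enoate F3. Acetylation (Ac2O, pyridine, DMAP) gives 10 without a resolution.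

Step 14. The ene reaction may give the 4α-hydroperoxy-Δ5 regioisomer or mixtures. The fallback sets out from 18 and comes back at 19. Epoxidation of the electron-rich tetrasubstituted alkene from the α face (m-CPBA, NaHCO3, CH2Cl2, 0 °C; the acrylate is inert) gives methyl 8β-acetoxy-4α,5α-epoxy-3β-(2-methylpropanoyloxy)eudesm-11(13)-en-12-oate F4. Base-induced isomerisation of the epoxide with diethylaluminium 2,2,6,6-tetramethylpiperidide (toluene, 0 °C), which removes a syn hydrogen of the C15 methyl group, gives the tertiary allylic alcohol methyl 8β-acetoxy-5α-hydroxy-3β-(2-methylpropanoyloxy)eudesma-4(15),11(13)-dien-12-oate F5. Acid-catalysed perhydrolysis (anhydrous H2O2 in Et2O, catalytic H2SO4, 0 °C) exchanges OH for OOH through the allyl cation, with H2O2 attacking C5 from the open α face, to give 19.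

Further compounds
F0 | step 10 | none | none
F1 | step 6 | methyl (2E)-5,5-dimethoxy-2-[(4,4,5,5-tetramethyl-1,3,2-dioxaborolan-2-yl)methyl]pent-2-enoate | CC1(C)OB(C/C(C(=O)OC)=C\CC(OC)OC)OC1(C)C
F2 | step 6 | methyl (3R,4R)-3-(2,2-dimethoxyethyl)-6-methyl-2-methylidene-4-[(4,4,5,5-tetramethyl-1,3,2-dioxaborolan-2-yl)oxy]hept-6-enoate | C=C(C(=O)OC)[C@@H](CC(OC)OC)[C@H](OB1OC(C)(C)C(C)(C)O1)CC(C)=C
F3 | step 6 | methyl (3R,4R)-3-(2,2-dimethoxyethyl)-4-hydroxy-6-methyl-2-methylidenehept-6-enoate (single enantiomer of 9) | C=C(C(=O)OC)[C@@H](CC(OC)OC)[C@H](O)CC(C)=C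
F4 | step 14 | methyl 8β-acetoxy-4α,5α-epoxy-3β-(2-methylpropanoyloxy)eudesm-11(13)-en-12-oate | C=C(C(=O)OC)[C@H]1C[C@@]2(O3)[C@@]3(C)[C@@H](OC(=O)C(C)C)CC[C@]2(C)C[C@H]1OC(C)=O
F5 | step 14 | methyl 8β-acetoxy-5α-hydroxy-3β-(2-methylpropanoyloxy)eudesma-4(15),11(13)-dien-12-oate | C=C(C(=O)OC)[C@H]1C[C@@]2(O)C(=C)[C@@H](OC(=O)C(C)C)CC[C@]2(C)C[C@H]1OC(C)=O
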